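**Plan**

1. Numbering: lactone ring A is O1–C2(=O)–C3=C4–C5–C6; the chain is C1'=C2'–C3'H2–C4'(OH)–C5'H2–C6'(OAc)–C7'=C8'–Ph. Retrosynthesis: C3=C4 is traced back to a phenylselanyl group on C3 and the O1–C2 bond to a δ-hydroxy methyl ester; the chain is then cut at C3'–C4' and at C6–C1' around the three-carbon unit C1'–C3'.
2. Enabling feature: C6(O1)–C1'=C2'–C3'H2–C4'(OH) is an (E)-alkene flanked by an allylic and a homoallylic carbinol in a 1,5-anti relation, the imprint of two successive allylborations by one γ-boryl allylborane.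
3. Forward: an allenylboronate and a chiral dialkylborane give the bifunctional reagent, which joins an aldehyde carrying C2–C6 of ring A (latent unsaturation) and an aldehyde carrying C4'–C8' (acetate in place) in one pot. Ring A then closes by lactonisation of the C6 hydroxyl alone, and selenoxide elimination unveils C3=C4.
4. Stereochemistry: C6' from asymmetric allylboration of cinnamaldehyde; C6 from reagent control by isopinocampheyl groups; C4' and the E geometry of C1'=C2' by chirality transfer from a transient α-boryl carbon.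

Key step: step 8

Remark: from step 3 to step 9 the selenium-bearing carbon is an uncontrolled stereocentre (epimer mixtures, drawn without configuration) that is removed in step 10; isopinocampheyl boranes made from (+)-α-pinene are taken to attack the Si face of an aldehyde and those from (−)-α-pinene the Re face, the usual sense for this reagent class.

**Route**

Step 1
Reactants: 1 propargyl bromide (3-bromoprop-1-yne)
Product: 4 5,5-dimethyl-2-(propa-1,2-dien-1-yl)-1,3,2-dioxaborinane, via allenylmagnesium bromide 2 (not isolated), via allenylboronic acid 3 (not isolated)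
Conditions: Mg, HgCl2 (cat.), Et2O, 0 °C; B(OMe)3, −78 °C; aq. HCl; then 2,2-dimethylpropane-1,3-diol, MgSO4, Et2O, rt
Reagents that add atoms: trimethyl borate COB(OC)OC; 2,2-dimethylpropane-1,3-diol OCC(C)(C)CO
Why: The allenyl Grignard reagent is borylated by trimethyl borate, acidic hydrolysis gives the allenylboronic acid, and condensation with the 1,3-diol gives the small six-membered boronate needed later for E selectivity (Grignard borylation, then boronic ester formation).

Step 2
Reactants: 5 (−)-α-pinene
Product: 7 (+)-diisopinocampheylborane, both isopinocampheyl groups from (−)-α-pinene with boron on C3 trans to the C2 methyl and anti to the gem-dimethyl bridge, via monoisopinocampheylborane 6 (not isolated)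
Conditions: BH3·SMe2, THF, 0 °C; then 0 °C, 3 d with excess 5; solid collected under Ar
Reagents that add atoms: borane–dimethyl sulfide complex [BH3-][S+](C)C
Why: Two syn hydroborations of the trisubstituted alkene from the face opposite the gem-dimethyl bridge give the dialkylborane, and equilibration of the slurry with excess pinene should raise its enantiomeric purity (alkene hydroboration).

Step 3
Reactants: 8 methyl 5,5-dimethoxypentanoate
Product: 10 methyl 5,5-dimethoxy-2-(phenylselanyl)pentanoate (racemic), via lithium ester enolate 9 (not isolated)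
Conditions: LiN(iPr)2, THF, −78 °C; PhSeBr, −78 °C
Reagents that add atoms: benzeneselenenyl bromide Br[Se]c1ccccc1
Why: Kinetic deprotonation gives the ester enolate, which is selenenylated at carbon by the electrophilic selenium reagent, placing the latent C3=C4 unsaturation of ring A (α-selenenylation of an ester enolate).

Step 4
Reactants: 10 methyl 5,5-dimethoxy-2-(phenylselanyl)pentanoate
Product: 11 methyl 5-oxo-2-(phenylselanyl)pentanoate (racemic)
Conditions: CF3CO2H/H2O (1:1), CHCl3, 0 °C to rt
Reagents that add atoms: water O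
Why: Aqueous acid hydrolyses the dimethyl acetal through its oxocarbenium ion while the methyl ester and the selenide should be untouched (acetal hydrolysis).

Step 5
Reactants: 12 (E)-cinnamaldehyde; 13 (−)-B-methoxydiisopinocampheylborane (isopinocampheyl groups from (+)-α-pinene)
Product: 16 (3S,1E)-1-phenylhexa-1,5-dien-3-ol, via B-allyldiisopinocampheylborane 14 (not isolated), via diisopinocampheylborinate ester 15 (not isolated)
Conditions: 13, allylMgBr, Et2O, 0 °C to rt; then 12, −78 °C; then NaOH, H2O2, 0 °C to rt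
Reagents that add atoms: allylmagnesium bromide C=CC[Mg]Br
Why: The allylborane adds 1,2 to the enal through a chair six-membered transition state in which the isopinocampheyl groups from (+)-α-pinene direct the allyl group to the Si face, which sets C6' as S (Brown allylboration).

Step 6
Reactants: 16 (3S,1E)-1-phenylhexa-1,5-dien-3-ol
Product: 17 (3S,1E)-1-phenylhexa-1,5-dien-3-yl acetate
Conditions: Ac2O, pyridine, DMAP (cat.), CH2Cl2, 0 °C to rt
Reagents that add atoms: acetic anhydride CC(=O)OC(C)=O
Why: DMAP-catalysed acylation of the secondary allylic alcohol installs the C6' acetate with retention, so no late differentiation of hydroxyl groups is needed (esterification).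

Step 7
Reactants: 17 (3S,1E)-1-phenylhexa-1,5-dien-3-yl acetate
Product: 19 (1E,3S)-5-oxo-1-phenylpent-1-en-3-yl acetate, via terminal 1,2-diol 18 (not isolated)
Conditions: OsO4 (2 mol %), NaIO4, 2,6-lutidine, 1,4-dioxane/H2O (3:1), 0 °C to rt; crude aldehyde used at once
Reagents that add atoms: osmium tetroxide O=[Os](=O)(=O)=O; sodium periodate [Na+].[O-]I(=O)(=O)=O
Why: OsO4 should dihydroxylate the accessible monosubstituted alkene in preference to the conjugated styrenyl alkene that is deactivated by the allylic acetoxy group, and NaIO4 cleaves the diol and reoxidises osmium (Johnson–Lemieux oxidation).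

Step 8
Reactants: 4 5,5-dimethyl-2-(propa-1,2-dien-1-yl)-1,3,2-dioxaborinane; 7 (+)-diisopinocampheylborane; 11 methyl 5-oxo-2-(phenylselanyl)pentanoate; 19 (1E,3S)-5-oxo-1-phenylpent-1-en-3-yl acetate
Product: 23 methyl (5S,6E,9R,11S,12E)-11-acetoxy-5,9-dihydroxy-13-phenyl-2-(phenylselanyl)trideca-6,12-dienoate (epimers at C2), via γ-boryl allylborane 20 (not isolated), via α-boryl homoallyl borinate 21 (not isolated), via bis-O-borylated diol 22 (not isolated)
Conditions: 7, 4, Et2O, −25 to 0 °C, 3 h; 11 (0.9 equiv), −78 °C, 3 h; 19 (0.7 equiv), −78 to 23 °C, 36 h; then HOCH2CH2NH2, 23 °C, aqueous work-up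
Reagents that add atoms: none
Why: Hydroboration of the terminal allene C=C of 4 by 7 gives the (E)-γ-boryl allylborane 20, whose dialkylallylborane terminus adds to aldehyde 11 at −78 °C through a chair Zimmerman–Traxler transition state (Re-face attack under control of the isopinocampheyl groups, E geometry giving the anti adduct), fixing C6 as S and creating the α-boryl stereocentre of 21. The less reactive allylboronate 21 then adds to aldehyde 19 on warming, again through a six-membered chair with allylic transposition, which forms the C3'–C4' bond and the C1'=C2' double bond at once. The closest known reaction type is the one-pot double allylboration of two aldehydes by a γ-boryl-substituted allylborane that gives (E)-1,5-anti-diols. No ring is closed. C4' (R) is set by 1,3-chirality transfer from the α-boryl carbon, whose substituent sits pseudo-equatorial under the small dioxaborinane ester, and the same preference makes the new olefin E, while C6' of 19 is a spectator. The step needs each aldehyde to meet only its own boron terminus, which the large rate difference between the dialkylallylborane and the allylboronate secures through the order and temperature of addition; the non-oxidative work-up spares the selenide.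

Step 9
Reactants: 23 methyl (5S,6E,9R,11S,12E)-11-acetoxy-5,9-dihydroxy-13-phenyl-2-(phenylselanyl)trideca-6,12-dienoate
Product: 24 (1E,3S,5R,7E)-5-hydroxy-8-[(2S)-6-oxo-5-(phenylselanyl)tetrahydro-2H-pyran-2-yl]-1-phenylocta-1,7-dien-3-yl acetate (epimers at the selenium-bearing carbon)
Conditions: pyridinium p-toluenesulfonate (cat.), toluene, 45 °C
Reagents that add atoms: none
Why: Mild acid-catalysed intramolecular transesterification closes ring A by 6-exo-trig attack of the C6 hydroxyl on the ester, whereas the C4' hydroxyl would need a ten-membered ring, so the two alcohols are told apart without protection (lactonisation).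

Step 10
Reactants: 24 (1E,3S,5R,7E)-5-hydroxy-8-[(2S)-6-oxo-5-(phenylselanyl)tetrahydro-2H-pyran-2-yl]-1-phenylocta-1,7-dien-3-yl acetate
Product: 26 (1E,3S,5R,7E)-5-hydroxy-8-[(2S)-6-oxo-3,6-dihydro-2H-pyran-2-yl]-1-phenylocta-1,7-dien-3-yl acetate, via selenoxide 25 (not isolated)
Conditions: NaIO4, NaHCO3, THF/H2O (3:1), 0 °C to rt
Reagents that add atoms: none
Why: Periodate oxidises the selenide to the selenoxide, which eliminates syn at or below room temperature with a hydrogen of the neighbouring ring CH2 (the only β-hydrogens), so both selenide epimers should converge on the C3=C4 double bond of ring A (selenoxide elimination).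

**Compound list**

1 | propargyl bromide | C#CCBr | starting material
2 | allenylmagnesium bromide | C=C=C[Mg]Br | intermediate
3 | allenylboronic acid | C=C=CB(O)O | intermediate
4 | 5,5-dimethyl-2-(propa-1,2-dien-1-yl)-1,3,2-dioxaborinane | C=C=CB1OCC(C)(C)CO1 | intermediate
5 | (−)-α-pinene, (1S,5S) | CC1=CC[C@H]2C[C@@H]1C2(C)C | starting material
6 | monoisopinocampheylborane (from (−)-α-pinene) | C[C@H]1[C@@H]2C[C@@H](C2(C)C)C[C@@H]1B | intermediate
7 | (+)-diisopinocampheylborane (from (−)-α-pinene) | C[C@H]1[C@@H]2C[C@@H](C2(C)C)C[C@@H]1B[C@H]1C[C@H]2C[C@@H]([C@@H]1C)C2(C)C | intermediate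
8 | methyl 5,5-dimethoxypentanoate | COC(=O)CCCC(OC)OC | starting material
9 | lithium enolate of 8 | COC(O[Li])=CCCC(OC)OC | intermediate
10 | methyl 5,5-dimethoxy-2-(phenylselanyl)pentanoate (racemic) | COC(=O)C([Se]c1ccccc1)CCC(OC)OC | intermediate
11 | methyl 5-oxo-2-(phenylselanyl)pentanoate (racemic) | COC(=O)C([Se]c1ccccc1)CCC=O | intermediate
12 | (E)-cinnamaldehyde | O=C/C=C/c1ccccc1 | starting material
13 | (−)-B-methoxydiisopinocampheylborane (from (+)-α-pinene) | C[C@@H]1[C@H]2C[C@H](C2(C)C)C[C@H]1B(OC)[C@@H]1C[C@@H]2C[C@H]([C@H]1C)C2(C)C | starting material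
14 | (−)-B-allyldiisopinocampheylborane | C[C@@H]1[C@H]2C[C@H](C2(C)C)C[C@H]1B(CC=C)[C@@H]1C[C@@H]2C[C@H]([C@H]1C)C2(C)C | intermediate
15 | (3S,1E)-1-phenylhexa-1,5-dien-3-yl diisopinocampheylborinate | C[C@@H]1[C@H]2C[C@H](C2(C)C)C[C@H]1B(O[C@H](/C=C/c1ccccc1)CC=C)[C@@H]1C[C@@H]2C[C@H]([C@H]1C)C2(C)C | intermediate
16 | (3S,1E)-1-phenylhexa-1,5-dien-3-ol | O[C@H](/C=C/c1ccccc1)CC=C | intermediate
17 | (3S,1E)-1-phenylhexa-1,5-dien-3-yl acetate | CC(=O)O[C@H](/C=C/c1ccccc1)CC=C | intermediate
18 | (4S,5E)-1,2-dihydroxy-6-phenylhex-5-en-4-yl acetate (epimers at C2) | CC(=O)O[C@H](/C=C/c1ccccc1)CC(O)CO | intermediate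
19 | (1E,3S)-5-oxo-1-phenylpent-1-en-3-yl acetate | CC(=O)O[C@H](/C=C/c1ccccc1)CC=O | intermediate
20 | (E)-[3-(5,5-dimethyl-1,3,2-dioxaborinan-2-yl)prop-2-en-1-yl]diisopinocampheylborane | C[C@H]1[C@@H]2C[C@@H](C2(C)C)C[C@@H]1B(C/C=C/B1OCC(C)(C)CO1)[C@H]1C[C@H]2C[C@@H]([C@@H]1C)C2(C)C | intermediate
21 | methyl (5S,6R)-5-[(diisopinocampheylboranyl)oxy]-6-(5,5-dimethyl-1,3,2-dioxaborinan-2-yl)-2-(phenylselanyl)oct-7-enoate | COC(=O)C([Se]c1ccccc1)CC[C@H](OB([C@H]1C[C@H]2C[C@@H]([C@@H]1C)C2(C)C)[C@H]1C[C@H]2C[C@@H]([C@@H]1C)C2(C)C)[C@@H](C=C)B1OCC(C)(C)CO1 | intermediate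
22 | 23 with the C5 oxygen as diisopinocampheylborinate and the C9 oxygen as 5,5-dimethyl-1,3,2-dioxaborinan-2-yl borate | CC(=O)O[C@H](/C=C/c1ccccc1)C[C@H](OB1OCC(C)(C)CO1)C/C=C/[C@@H](OB([C@H]1C[C@H]2C[C@@H]([C@@H]1C)C2(C)C)[C@H]1C[C@H]2C[C@@H]([C@@H]1C)C2(C)C)CCC([Se]c1ccccc1)C(=O)OC | intermediate
23 | methyl (5S,6E,9R,11S,12E)-11-acetoxy-5,9-dihydroxy-13-phenyl-2-(phenylselanyl)trideca-6,12-dienoate | CC(=O)O[C@H](/C=C/c1ccccc1)C[C@H](O)C/C=C/[C@@H](O)CCC([Se]c1ccccc1)C(=O)OC | intermediate
24 | (1E,3S,5R,7E)-5-hydroxy-8-[(2S)-6-oxo-5-(phenylselanyl)tetrahydro-2H-pyran-2-yl]-1-phenylocta-1,7-dien-3-yl acetate | CC(=O)O[C@H](/C=C/c1ccccc1)C[C@H](O)C/C=C/[C@@H]1CCC([Se]c2ccccc2)C(=O)O1 | intermediate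
25 | selenoxide of 24 | CC(=O)O[C@H](/C=C/c1ccccc1)C[C@H](O)C/C=C/[C@@H]1CCC([Se](=O)c2ccccc2)C(=O)O1 | intermediate
26 | (1E,3S,5R,7E)-5-hydroxy-8-[(2S)-6-oxo-3,6-dihydro-2H-pyran-2-yl]-1-phenylocta-1,7-dien-3-yl acetate | CC(=O)O[C@H](/C=C/c1ccccc1)C[C@H](O)C/C=C/[C@@H]1CC=CC(=O)O1 | target

**Step count**

Total steps: 10. Longest linear sequence: 6 (steps 5, 6, 7, 8, 9, 10).

**Steps most likely to fail**

Step 8. What may go wrong: erosion of olefin geometry and of chirality transfer in the second allylboration, and β-elimination of acetic acid from aldehyde 19 during the long reaction at ambient temperature. Fallback: the C3'–C4' bond would be made by a simple asymmetric allylboration and C1'=C2' by cross-metathesis. The fallback sets out from 19. Addition of commercial (+)-B-allyldiisopinocampheylborane (from (−)-α-pinene, Re-face attack, −78 °C, ethanolamine work-up) should give (1E,3S,5R)-5-hydroxy-1-phenylocta-1,7-dien-3-yl acetate F1. The partner is built from acrolein: allylboration with commercial (−)-B-allyldiisopinocampheylborane gives (S)-hexa-1,5-dien-3-ol F2, acryloyl chloride and Et3N give (S)-hexa-1,5-dien-3-yl acrylate F3, and ring-closing metathesis with second-generation Grubbs catalyst gives (S)-6-vinyl-5,6-dihydro-2H-pyran-2-one F4. Cross-metathesis of F1 with an excess of F4 (second-generation Hoveyda–Grubbs catalyst, CH2Cl2, 40 °C) comes back to the route at the target 26.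

Step 7. What may go wrong: loss of site selectivity in the osmylation (attack on the styrenyl alkene) and elimination of acetic acid from the β-acetoxy aldehyde on isolation. Fallback: an aldol route in which no alkene has to be told from another, setting out from 12. An enantioselective Mukaiyama aldol addition of 1-(tert-butyldimethylsilyloxy)-1-methoxyethene (SiCl4 with a chiral bisphosphoramide, enantiomer chosen for Si-face attack) should give methyl (3S,4E)-3-hydroxy-5-phenylpent-4-enoate F5. LiAlH4 reduction gives (3S,4E)-5-phenylpent-4-ene-1,3-diol F6. Selective silylation of the primary hydroxyl (TBSCl, imidazole) gives (3S,1E)-5-(tert-butyldimethylsilyloxy)-1-phenylpent-1-en-3-ol F7. Acetylation (Ac2O, pyridine) gives (3S,1E)-5-(tert-butyldimethylsilyloxy)-1-phenylpent-1-en-3-yl acetate F8. HF·pyridine gives (3S,1E)-5-hydroxy-1-phenylpent-1-en-3-yl acetate F9, and oxidation with Dess–Martin periodinane comes back to the route at 19.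

Step 10. What may go wrong: addition of electrophilic selenium by-products to the alkenes and acetyl migration under the aqueous oxidative conditions. Fallback: the unsaturation is released by a thermal, non-oxidative sulfoxide pyrolysis, setting out from 8. Sulfenylation of the enolate (LiN(iPr)2, then PhSSPh) gives methyl 5,5-dimethoxy-2-(phenylsulfanyl)pentanoate F10, and acetal hydrolysis gives methyl 5-oxo-2-(phenylsulfanyl)pentanoate F11. The one-pot coupling with 4, 7 and 19 as in step 8 should give methyl (5S,6E,9R,11S,12E)-11-acetoxy-5,9-dihydroxy-13-phenyl-2-(phenylsulfanyl)trideca-6,12-dienoate F12. Lactonisation as in step 9 gives (1E,3S,5R,7E)-5-hydroxy-8-[(2S)-6-oxo-5-(phenylsulfanyl)tetrahydro-2H-pyran-2-yl]-1-phenylocta-1,7-dien-3-yl acetate F13. Oxidation at sulfur with one equivalent of mCPBA at −78 °C gives the sulfoxide of that lactone F14, and heating in toluene at 110 °C over CaCO3 comes back to the route at the target 26.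

**Further compounds**

F1 | step 8 | (1E,3S,5R)-5-hydroxy-1-phenylocta-1,7-dien-3-yl acetate | CC(=O)O[C@H](/C=C/c1ccccc1)C[C@H](O)CC=C
F2 | step 8 | (S)-hexa-1,5-dien-3-ol | C=C[C@@H](O)CC=C
F3 | step 8 | (S)-hexa-1,5-dien-3-yl acrylate | C=CC(=O)O[C@H](C=C)CC=C
F4 | step 8 | (S)-6-vinyl-5,6-dihydro-2H-pyran-2-one | C=C[C@@H]1CC=CC(=O)O1
F5 | step 7 | methyl (3S,4E)-3-hydroxy-5-phenylpent-4-enoate | COC(=O)C[C@H](O)/C=C/c1ccccc1
F6 | step 7 | (3S,4E)-5-phenylpent-4-ene-1,3-diol | OCC[C@H](O)/C=C/c1ccccc1
F7 | step 7 | (3S,1E)-5-(tert-butyldimethylsilyloxy)-1-phenylpent-1-en-3-ol | CC(C)(C)[Si](C)(C)OCC[C@H](O)/C=C/c1ccccc1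
F8 | step 7 | (3S,1E)-5-(tert-butyldimethylsilyloxy)-1-phenylpent-1-en-3-yl acetate | CC(=O)O[C@H](/C=C/c1ccccc1)CCO[Si](C)(C)C(C)(C)C
F9 | step 7 | (3S,1E)-5-hydroxy-1-phenylpent-1-en-3-yl acetate | CC(=O)O[C@H](/C=C/c1ccccc1)CCO
F10 | step 10 | methyl 5,5-dimethoxy-2-(phenylsulfanyl)pentanoate | COC(=O)C(Sc1ccccc1)CCC(OC)OC
F11 | step 10 | methyl 5-oxo-2-(phenylsulfanyl)pentanoate | COC(=O)C(Sc1ccccc1)CCC=O
F12 | step 10 | methyl (5S,6E,9R,11S,12E)-11-acetoxy-5,9-dihydroxy-13-phenyl-2-(phenylsulfanyl)trideca-6,12-dienoate | CC(=O)O[C@H](/C=C/c1ccccc1)C[C@H](O)C/C=C/[C@@H](O)CCC(Sc1ccccc1)C(=O)OC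
F13 | step 10 | (1E,3S,5R,7E)-5-hydroxy-8-[(2S)-6-oxo-5-(phenylsulfanyl)tetrahydro-2H-pyran-2-yl]-1-phenylocta-1,7-dien-3-yl acetate | CC(=O)O[C@H](/C=C/c1ccccc1)C[C@H](O)C/C=C/[C@@H]1CCC(Sc2ccccc2)C(=O)O1
F14 | step 10 | sulfoxide of F13 | CC(=O)O[C@H](/C=C/c1ccccc1)C[C@H](O)C/C=C/[C@@H]1CCC(S(=O)c2ccccc2)C(=O)O1
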